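(The data are simulated for substances that don't exist; noise was put on by code.)

Z and Q are charged in equal amounts, 17 mM each, but they do not fall together: at 2.50 h blue holds 12.3% of Z against 25.7% of Q.

all flasks: Z 17 mM; Q 17 mM; G 0.1 mol%

| run | J | remark | time |
|---|---|---|---|
| amber | 2.8 equiv (fed, over 1.0 h) | run made earlier |  |
| blue | 4 equiv (fed, over 1.0 h) | run made earlier |  |
| Monday's | 3.00 equiv (fed, over 1.0 h) |  | 5.0 h |
| Saturday's | 2.00 equiv (fed, over 1.0 h) |  | 5.0 h |

| run | time / h | Q / % | Z / % |
|---|---|---|---|
| amber | 0.200 | 50.3 | 49.4 |
| amber | 0.333 | 48.9 | 46.7 |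
| amber | 0.500 | 49.2 | 46.4 |
| amber | 0.833 | 45.0 | 40.8 |
| amber | 1.50 | 40.5 | 29.9 |
| amber | 2.50 | 34.1 | 21.4 |
| blue | 0.417 | 49.8 | 46.1 |
| blue | 0.833 | 44.2 | 38.1 |
| blue | 1.33 | 37.6 | 27.0 |
| blue | 1.50 | 33.8 | 23.5 |
| blue | 2.00 | 29.5 | 16.9 |
| blue | 2.50 | 25.7 | 12.3 |

(readings scatter by 1 percentage point)

- G is single-handed; Z and Q are mirror images of each other, charged as a racemate, each of them at the stated concentration
- the analysis behind the earlier runs scatters by 1 percentage point, standard deviation
- an excess is the difference of the two amounts in percent of their sum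
- an excess is below zero if the other one leads

- which one finishes higher in excess of Q over Z among what is left of the two ("neither" within 2 percentage points) (Monday's / Saturday's / neither)
- excess of Q over Z among what is left of the two at the end, Monday's
- excess of Q over Z among what is left of the two at the end, Saturday's

Bench note for Monday's and Saturday's flasks. The quantity to carry is the selectivity factor s, the log loss of Z divided by the log loss of Q, read from blue's last readings:

s = 2.11

part of Q left = (part of Z left)^(1/s)

excess = (part of Q left − part of Z left) / (part of Q left + part of Z left)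

Amber's last Z then calls for 33.4% of Q, and amber read 34.1%.

Amber's log loss of Z rises at 0.334 /h late in the run. Held at that pace, it reaches 1.68 at 5.0 h. Scaling by the J charged is rough, since blue over amber reads 1.65 for a dose ratio of 1.43.

Monday's: Z left 16.4%, excess 44.2%

Saturday's: Z left 30.0%, excess 30.6%

So Monday's should finish higher. Blue, with more J, holds less Z than amber, and on the rule the excess rises as Z is lost.

The forecast, holding that “part of J is lost”, names Monday's with 44% and 20%, and so parts from this reckoning on Saturday's.

The flask gives Monday's higher, with 47.3% on Monday's and 31.1% on Saturday's.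

    J + G + Z → G + L (k = 1.00 × 10⁶ /M²/h)
    J + G + Q → G + E (k = 4.70 × 10⁵ /M²/h)
    J ⇌ X (K = 0.350, k = 8.90 /h)
    J → D (k = 0.00110 /h)

Monday's keeps 14% of its charged Z at 5.00 h, and the rule turns that into 39.8% of Q, against 40% in the flask. The neighbour is Monday's flask with G cut to 0.025 mol%. It keeps 54% of its Z at 5.00 h, so the rule calls for 74.4% of Q and an excess of 16.3%. That flask holds 75% of its Q, at an excess of 16.4%.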